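Temperature, and the moment at 30 s when dusk changes it, is what we vary here.

    substrate + partner → open intermediate + by-product (k1 = 196 L mol⁻¹ s⁻¹, Ea1 = 47.0 kJ mol⁻¹)
    open intermediate ⇌ target (K2 = 0.62, k2 = 0.0233 s⁻¹, Ea2 = 80.0 kJ mol⁻¹, ΔH2 = −29.0 kJ mol⁻¹)
    open intermediate ⇌ isomer of the product (K3 = 80.4, k3 = 6.66 × 10⁻⁴ s⁻¹, Ea3 = 78.0 kJ mol⁻¹, ΔH3 = 11.0 kJ mol⁻¹)
    gas ⇌ partner, rate k4*(csat - [partner]) (k4 = 1.54 s⁻¹, csat = 0.041 mM)
    substrate + by-product → side product (k5 = 35.9 L mol⁻¹ s⁻¹, Ea5 = 43.0 kJ mol⁻¹)
    open intermediate + capture agent → trapped intermediate (k6 = 25.3 L mol⁻¹ s⁻¹, Ea6 = 39.0 kJ mol⁻¹)
    (constants at 25 °C)

all flasks: substrate 0.50 mM; gas 0.041 mM (held); capture agent 0.150 mM; time 40 s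
- midnight: temperature −35 °C
- winter: temperature 25 °C
- dusk: at −35 °C until 30 s, from then on at 25 °C
- spring: temperature −5 °C

- at the start none of partner is dissolved
- the list of constants is for 25 °C, to be carried to other temperatures by the activation energies and enthalpies

- which flask leads in share of target in all that became target or isomer of the product or side product or trapped intermediate ("all alike" within 1.5 percentage points) (midnight / winter / dusk / spring / all alike)
- share of target in all that became target or isomer of the product or side product or trapped intermediate, midnight
- share of target in all that became target or isomer of the product or side product or trapped intermediate, winter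
- share of target in all that became target or isomer of the product or side product or trapped intermediate, dusk
- share of target in all that became target or isomer of the product or side product or trapped intermediate, spring

We follow a warm flask in slow motion. In the first instants partner dissolves with a characteristic time of 0.649 s, and its transfer coefficient of 1.54 s⁻¹ stands far above the 0.0980 s⁻¹ at which the charged substrate consumes it. We therefore hold partner near 0.041 mM, and step 1 becomes pseudo-first-order in substrate, with 0.00804 s⁻¹ at 25 °C.

Each event of step 1 gives one open intermediate and one by-product, so the two pools rise together. In the middle of the run, then, side product forms at its rate constant times substrate times a by-product amount that we take as about equal to the open intermediate. Step 5 draws on by-product and not on the open intermediate, but in the count of products it then stands like one more first-order outlet of that pool, of size 0.0180 s⁻¹, beside 0.0233 s⁻¹ to target, 6.66 × 10⁻⁴ s⁻¹ to isomer of the product and 0.00379 s⁻¹ to trapped intermediate. The size of the pool cancels from the comparison, and so does time, as long as the return of target is left aside. Target's outlet over the sum of the outlets comes to 51.0% at 25 °C; we call this ratio, reckoned with the charged substrate and capture agent, the branch share.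

Carried to −35 °C by the activation energies, target's outlet falls to 6.86 × 10⁻⁶ s⁻¹ out of a sum of 3.06 × 10⁻⁴ s⁻¹, so the branch share for midnight is 2.24%. At −5 °C the same reckoning gives spring 16.2%. The share climbs with temperature because the barrier of step 2 is higher than that of step 5. In dusk, hardly any of the cold pool has left it by the change, so the warm stretch opens with two equal pools and the warm branch share.

In a warm stretch target also returns to open intermediate, and the approach of step 2 to its balance takes 16.4 s at 25 °C. Winter runs longer than this, whereas the warm stretch of dusk lasts 10.0 s, which is shorter. We therefore commit to dusk just under 51.0%, winter lower, and the two cold flasks at their branch shares.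

The forecast names dusk, with 2.2% for midnight, 41% for winter, 46% for dusk and 16.7% for spring, on the ground that “Dusk edges winter because its short warm stretch at the end has built little by-product and the target has not yet begun to run back”. We share the leader and the return of target, but we differ on by-product, which we keep in step with the open intermediate, and our warm branch share of 51.0% stands above its 46%.

The simulation gives dusk the lead, with 48.3% against 42.5% for winter, 16.6% for spring and 2.25% for midnight. At 40.0 s dusk holds 0.0343 mM of by-product beside 0.0329 mM of open intermediate. For the neighbour of dusk charged with 0.30 mM of substrate, the warm branch share reckons to 60.5%, and that flask gives 57.4%.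

All constants belong to no real substance; the result is computed.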